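**Retrosynthetic overview**

1. The target is a (2R,3S,4R,5R)-oxolan-3-ol with aryl (C2), methyl (C3), methyl (C4) and aryl (C5) all cis and the C3 hydroxyl on the other face. The end game is hydrogenolysis of two benzyl ethers, preceded by a C3–Si → C3–OH oxidation with retention.
2. Key disconnection: a formal (3+2) annulation that makes C4–C5 and O1–C2 in one operation from O-benzylvanillin (C5=O1) and an (R,E)-α-aryl-β-methylcrotylsilane (C2–C3–C4). The ring closes when the alkoxide O1 attacks C2 after silicon has moved from C2 to C3.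
3. Enabling feature: the O1–C2–C3–O array of the oxolane ring, that is, a tertiary C3 hydroxyl anti to the O1–C2 bond, next to a C2 that is benzylic to a 4-oxygenated arene. The C3 oxygen is the trace of the migrating silyl group, and the C2 aryl stabilises the cation that O1 captures.
4. The allylsilane comes from a nickel-catalysed enantioconvergent reductive coupling of a racemic (chlorobenzyl)silane with (E)-2-bromobut-2-ene; the silane comes from 4-(benzyloxy)-3-methoxybenzyl alcohol by chlorination and carbenoid silylation.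
5. Ring order: both benzene rings are bought; the oxolane, the only ring made, is formed in step 4.

Key step: step 4

Assumption: 4-(benzyloxy)-3-methoxybenzyl alcohol, 4-(benzyloxy)-3-methoxybenzaldehyde, isomerically pure (E)-2-bromobut-2-ene and chloro(dimethyl)phenylsilane are taken as commercial; the sense of induction of the nickel/bis(oxazoline) catalyst is not predicted here, so the ligand antipode that delivers the (R)-allylsilane is to be chosen in a first run.

**Route**

Step 1
Reactants: 1 [4-(benzyloxy)-3-methoxyphenyl]methanol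
Product: 2 1-(benzyloxy)-4-(chloromethyl)-2-methoxybenzene
Conditions: SOCl2 (1.2 equiv), CH2Cl2, 0 °C → rt
Reagents that add atoms: thionyl chloride, O=S(Cl)Cl
Why: Deoxychlorination of an electron-rich benzylic alcohol through its chlorosulfite is fast at 0 °C and leaves the aryl benzyl ether untouched; no stereocenter is formed.

Step 2
Reactants: 2 1-(benzyloxy)-4-(chloromethyl)-2-methoxybenzene
Product: 4 rac-{[4-(benzyloxy)-3-methoxyphenyl](chloro)methyl}dimethyl(phenyl)silane, via α-chlorobenzyllithium 3 (not isolated)
Conditions: PhMe2SiCl (1.1 equiv), THF, −78 °C; LiN(iPr)2 (commercial solution, 1.15 equiv) added last, −78 °C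
Reagents that add atoms: chloro(dimethyl)phenylsilane, C[Si](C)(Cl)c1ccccc1
Why: Benzylic α-lithiation of the benzyl chloride under internal-quench conditions (carbenoid silylation) should trap the short-lived carbenoid 3 on silicon before it can self-couple, because the hindered amide base tolerates the chlorosilane at −78 °C; the new stereocenter is made racemic on purpose, since step 3 is stereoconvergent.

Step 3
Reactants: 4 rac-{[4-(benzyloxy)-3-methoxyphenyl](chloro)methyl}dimethyl(phenyl)silane; 5 (E)-2-bromobut-2-ene
Product: 6 {(1R,2E)-1-[4-(benzyloxy)-3-methoxyphenyl]-2-methylbut-2-en-1-yl}dimethyl(phenyl)silane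
Conditions: NiCl2(dme) (10 mol %), chiral indane-fused bis(oxazoline) ligand (11 mol %), cobalt phthalocyanine Co(C32H16N8) (5 mol %), Mn powder (3 equiv), NMP, 5 °C
Reagents that add atoms: none
Why: In this nickel-catalysed enantioconvergent reductive cross-electrophile coupling of a racemic (chlorobenzyl)silane with an alkenyl bromide, chlorine abstraction gives a planar α-silyl benzylic radical that is captured by the chiral alkenylnickel species, so the ligand sets the silicon-bearing stereocenter as (R) while the E geometry of 5 (the two methyls cis) is carried over.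

Step 4
Reactants: 6 {(1R,2E)-1-[4-(benzyloxy)-3-methoxyphenyl]-2-methylbut-2-en-1-yl}dimethyl(phenyl)silane; 7 4-(benzyloxy)-3-methoxybenzaldehyde
Product: 9 {(2R,3S,4R,5R)-2,5-bis[4-(benzyloxy)-3-methoxyphenyl]-3,4-dimethyloxolan-3-yl}dimethyl(phenyl)silane, via β-silyl benzylic cation 8 (not isolated)
Conditions: BF3·OEt2 (1.2 equiv), CH2Cl2, 4 Å MS, −78 → −45 °C; Et3N then aq. NaHCO3 quench at −78 °C
Reagents that add atoms: none
Why: BF3-activated 7 is attacked by the γ-carbon of 6 anti to its C–Si bond (anti-SE2′), which forms C4–C5 and a β-silyl cation; the PhMe2Si group then shifts suprafacially from C2 to C3 to give the silicon-bridged benzylic cation 8, and the boron-bound alkoxide O1 attacks C2 anti to silicon, forming the O1–C2 bond and closing the oxolane. The closest known reaction type is the Lewis acid-promoted (3+2) annulation of α-substituted (E)-crotylsilanes with aldehydes to 3-silyltetrahydrofurans. The oxolane is closed in a 5-endo mode (opening of the silicon-bridged cation at its benzylic carbon C2), preferred over 4-exo attack at C3 because the positive charge sits at C2 next to the 4-benzyloxyaryl group. C4 is set by the (R)-silicon-bearing centre of 6 (electrophile anti to C–Si, hydrogen eclipsing the alkene), C5 by the open antiperiplanar transition state that gives the syn C4/C5 pair, C3 by the silyl shift on the face opposite the new C4–C5 bond (which, with the E-alkene, leaves the two methyls cis), and C2 by inversion in the anti ring closure (aryl cis to the C3 methyl, silicon trans). The step needs ring closure to outrun loss of the silyl group (Hosomi–Sakurai elimination) and needs the hydrogen-inside conformer of 6 to react; the poorly nucleofugal PhMe2Si group at −78 °C, the benzylic stabilisation of 8 and the product-like preference for aryl cis to methyl should secure this.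

Step 5
Reactants: 9 {(2R,3S,4R,5R)-2,5-bis[4-(benzyloxy)-3-methoxyphenyl]-3,4-dimethyloxolan-3-yl}dimethyl(phenyl)silane
Product: 10 (2R,3S,4R,5R)-2,5-bis[4-(benzyloxy)-3-methoxyphenyl]-3,4-dimethyloxolan-3-ol
Conditions: t-BuOOH (anhydrous, in decane), CsOH·H2O, n-Bu4NF, DMF, 23 → 70 °C
Reagents that add atoms: tert-butyl hydroperoxide, CC(C)(C)OO
Why: In this Tamao–Fleming oxidation under nucleophilic conditions suited to hindered phenylsilanes, hydroperoxide adds to fluoride-activated silicon and the carbon ligands migrate from Si to O, C3 with retention, so the hydroxyl should end up trans to the C2 aryl; the electron-rich arenes and benzyl ethers, which would not tolerate electrophilic dephenylation, are not touched.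

Step 6
Reactants: 10 (2R,3S,4R,5R)-2,5-bis[4-(benzyloxy)-3-methoxyphenyl]-3,4-dimethyloxolan-3-ol
Product: 11 (2R,3S,4R,5R)-2,5-bis(4-hydroxy-3-methoxyphenyl)-3,4-dimethyloxolan-3-ol
Conditions: H2 (1 atm), 10% Pd/C, EtOAc/MeOH, rt
Reagents that add atoms: none
Why: Hydrogenolysis of the two aryl benzyl ethers over palladium on carbon in a neutral solvent should be much faster than cleavage of the ring benzylic C–O bonds, so the four stereocenters are kept and the free bis-phenol is released.

**Compound list**

1 | [4-(benzyloxy)-3-methoxyphenyl]methanol | COc1cc(CO)ccc1OCc1ccccc1 | starting material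
2 | 1-(benzyloxy)-4-(chloromethyl)-2-methoxybenzene | COc1cc(CCl)ccc1OCc1ccccc1 | intermediate
3 | {[4-(benzyloxy)-3-methoxyphenyl](chloro)methyl}lithium, carbenoid formed and trapped in the flask | [Li]C(Cl)c1ccc(OCc2ccccc2)c(OC)c1 | intermediate
4 | rac-{[4-(benzyloxy)-3-methoxyphenyl](chloro)methyl}dimethyl(phenyl)silane | COc1cc(C(Cl)[Si](C)(C)c2ccccc2)ccc1OCc1ccccc1 | intermediate
5 | (E)-2-bromobut-2-ene (the two methyl groups cis) | C/C=C(\C)Br | starting material
6 | {(1R,2E)-1-[4-(benzyloxy)-3-methoxyphenyl]-2-methylbut-2-en-1-yl}dimethyl(phenyl)silane | C/C=C(\C)[C@H](c1ccc(OCc2ccccc2)c(OC)c1)[Si](C)(C)c1ccccc1 | intermediate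
7 | 4-(benzyloxy)-3-methoxybenzaldehyde (O-benzylvanillin) | COc1cc(C=O)ccc1OCc1ccccc1 | starting material
8 | BF3-bound alkoxide carrying the β-silyl (silicon-bridged) benzylic cation at C2, formed in the flask after C4–C5 bond formation and 1,2-silyl shift | F[B-](F)(F)O[C@@H](c1ccc(OCc2ccccc2)c(OC)c1)[C@@H](C)[C@@](C)([CH+]c1ccc(OCc2ccccc2)c(OC)c1)[Si](C)(C)c1ccccc1 | intermediate
9 | {(2R,3S,4R,5R)-2,5-bis[4-(benzyloxy)-3-methoxyphenyl]-3,4-dimethyloxolan-3-yl}dimethyl(phenyl)silane (aryl, methyl, methyl, aryl all cis; silyl on the other face) | COc1cc([C@H]2O[C@@H](c3ccc(OCc4ccccc4)c(OC)c3)[C@@H](C)[C@]2(C)[Si](C)(C)c5ccccc5)ccc1OCc1ccccc1 | intermediate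
10 | (2R,3S,4R,5R)-2,5-bis[4-(benzyloxy)-3-methoxyphenyl]-3,4-dimethyloxolan-3-ol | COc1cc([C@H]2O[C@@H](c3ccc(OCc4ccccc4)c(OC)c3)[C@@H](C)[C@]2(C)O)ccc1OCc1ccccc1 | intermediate
11 | (2R,3S,4R,5R)-2,5-bis(4-hydroxy-3-methoxyphenyl)-3,4-dimethyloxolan-3-ol | COc1cc([C@H]2O[C@@H](c3ccc(O)c(OC)c3)[C@@H](C)[C@]2(C)O)ccc1O | target

**Step count and risks**

Total step count: 6. Longest linear sequence: 6 steps (1 → 11); 5 and 7 enter as commercial partners.

Steps most likely to fail:

1. Step 4 (annulation). The β-silyl cation may lose its silyl group before the ring closes, giving the open-chain alkenol, or the aryl-inside conformer of the allylsilane may react and erode control at C2. The fallback sets out from 6 and 7 and comes back at 10, so step 5 is then not needed; it makes the elimination the intended course. TiCl4, CH2Cl2, −78 °C should give the Hosomi–Sakurai product (1R,2S,3E)-1,4-bis[4-(benzyloxy)-3-methoxyphenyl]-2,3-dimethylbut-3-en-1-ol F1, with the same anti-SE2′ control of C4 and C5. Shi epoxidation of its trisubstituted styrene with the L-fructose-derived ketone (KHSO5 as Oxone, K2CO3 buffer, MeCN/dimethoxymethane, 0 °C) should then give (1R,2R)-1-[4-(benzyloxy)-3-methoxyphenyl]-2-{(2S,3S)-3-[4-(benzyloxy)-3-methoxyphenyl]-2-methyloxiran-2-yl}propan-1-ol F2. Brief exposure to PPTS (CH2Cl2, −20 °C) is expected to trigger 5-endo opening of the epoxide at its benzylic carbon by the C5 hydroxyl with inversion, which forms the same O1–C2 bond, frees the C3 hydroxyl and gives 10.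

2. Step 5 (oxidation of the tertiary C–Si bond). Peroxide may fail to reach the hindered silicon on the quaternary C3, or base and fluoride may open the ring by β-elimination of silicon and O1. The fallback sets out from 2 and comes back at 10; it carries a silicon ligand that fluoride removes under mild conditions. Steps 2 to 4 run with commercial benzyl(chloro)dimethylsilane in place of PhMe2SiCl should give rac-benzyl{[4-(benzyloxy)-3-methoxyphenyl](chloro)methyl}dimethylsilane F3, then benzyl{(1R,2E)-1-[4-(benzyloxy)-3-methoxyphenyl]-2-methylbut-2-en-1-yl}dimethylsilane F4, then benzyl{(2R,3S,4R,5R)-2,5-bis[4-(benzyloxy)-3-methoxyphenyl]-3,4-dimethyloxolan-3-yl}dimethylsilane F5. n-Bu4NF (THF, rt) should cleave the Si–benzyl bond, and H2O2, KHCO3, MeOH/THF, 40 °C should then oxidise the resulting fluorosilane with retention to 10.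

3. Step 3 (reductive coupling). Capture of the benzylic radical by the hindered, trisubstituted alkenylnickel species may be slow, so that homocoupling or reduction of 4 takes over, or enantiocontrol may be low. The fallback sets out from 7 and comes back at 6; it takes the chirality from a reagent-controlled ketone reduction and transfers it by a stereospecific allylic substitution. Horner–Wadsworth–Emmons olefination of 7 with diethyl (3-oxobutan-2-yl)phosphonate (NaH, THF) should give (3E)-4-[4-(benzyloxy)-3-methoxyphenyl]-3-methylbut-3-en-2-one F6. CBS reduction ((S)-Me-CBS oxazaborolidine, BH3·SMe2, toluene, −40 °C) should give (2R,3E)-4-[4-(benzyloxy)-3-methoxyphenyl]-3-methylbut-3-en-2-ol F7, and PhNCO, Et3N, CH2Cl2 should give (2R,3E)-4-[4-(benzyloxy)-3-methoxyphenyl]-3-methylbut-3-en-2-yl N-phenylcarbamate F8. Deprotonation with n-BuLi, then CuI and PhMe2SiLi (THF, −78 → 0 °C) should deliver silicon intramolecularly, syn and SN2′, to the benzylic carbon; the (R)-carbinol is expected to give (R,E)-6.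

**Further compounds**

F1 | step 4 | (1R,2S,3E)-1,4-bis[4-(benzyloxy)-3-methoxyphenyl]-2,3-dimethylbut-3-en-1-ol | O[C@@H](c1ccc(OCc2ccccc2)c(OC)c1)[C@@H](C)/C(C)=C/c1ccc(OCc2ccccc2)c(OC)c1
F2 | step 4 | (1R,2R)-1-[4-(benzyloxy)-3-methoxyphenyl]-2-{(2S,3S)-3-[4-(benzyloxy)-3-methoxyphenyl]-2-methyloxiran-2-yl}propan-1-ol | O[C@@H](c1ccc(OCc2ccccc2)c(OC)c1)[C@@H](C)[C@]1(C)O[C@H]1c1ccc(OCc2ccccc2)c(OC)c1
F3 | step 5 | rac-benzyl{[4-(benzyloxy)-3-methoxyphenyl](chloro)methyl}dimethylsilane | COc1cc(C(Cl)[Si](C)(C)Cc2ccccc2)ccc1OCc1ccccc1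
F4 | step 5 | benzyl{(1R,2E)-1-[4-(benzyloxy)-3-methoxyphenyl]-2-methylbut-2-en-1-yl}dimethylsilane | C/C=C(\C)[C@H](c1ccc(OCc2ccccc2)c(OC)c1)[Si](C)(C)Cc1ccccc1
F5 | step 5 | benzyl{(2R,3S,4R,5R)-2,5-bis[4-(benzyloxy)-3-methoxyphenyl]-3,4-dimethyloxolan-3-yl}dimethylsilane | COc1cc([C@H]2O[C@@H](c3ccc(OCc4ccccc4)c(OC)c3)[C@@H](C)[C@]2(C)[Si](C)(C)Cc5ccccc5)ccc1OCc1ccccc1
F6 | step 3 | (3E)-4-[4-(benzyloxy)-3-methoxyphenyl]-3-methylbut-3-en-2-one | CC(=O)/C(C)=C/c1ccc(OCc2ccccc2)c(OC)c1
F7 | step 3 | (2R,3E)-4-[4-(benzyloxy)-3-methoxyphenyl]-3-methylbut-3-en-2-ol | C[C@@H](O)/C(C)=C/c1ccc(OCc2ccccc2)c(OC)c1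
F8 | step 3 | (2R,3E)-4-[4-(benzyloxy)-3-methoxyphenyl]-3-methylbut-3-en-2-yl N-phenylcarbamate | C[C@@H](OC(=O)Nc1ccccc1)/C(C)=C/c1ccc(OCc2ccccc2)c(OC)c1
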